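## Retrosynthetic overview

- Numbering used in the text: ring A = C1–C5 and C10 (C4 carries the two methyls; C5–H and C10–CH3 sit at the ring fusion); ring B = C5–C10 with the C8=C9 alkene; side chain C11–C16 runs from C9 to the butenolide.
- Late disconnections: C15=C16 (vinylogous Horner–Wadsworth–Emmons with a butenolide phosphonate), C12–C13 (B-alkyl Suzuki–Miyaura with a (Z)-iodobutenediol piece that carries the CH2OH), C9–C11 (Stille vinylation of the C8=C9 enol triflate of cis-decalone 7).
- Key disconnection: ring A is annulated last onto ring B by a one-flask [3+3] union of a C1–C2–C3 unit with monocyclic ketone 3. C3–C4 forms by addition of the tertiary C4 radical (from hydrogen-atom transfer to an isopropenyl group) to a 2-sulfonylallyl sulfone; C1–C10 then forms by Michael closure of the C10 enolate.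
- Enabling feature: ring A is a bare C1–C2–C3 trimethylene bridge between the two quaternary carbons C4 and C10, which are 1,3-related through C5. C4 with its two methyls is a latent isopropenyl group on C5, and C10 is α to C9, which can stay a carbonyl until the C8=C9 alkene is made. This is the pattern of a methylated dihydrocarvone, so (S)-carvone supplies ring B and the C5 stereocentre.
- Ring order: ring B (chiral pool) → ring A (step 3, sets both quaternary carbons and the cis fusion) → butenolide brought in intact.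

Key step: step 3

Remark: the target is read as drawn, with a cis A/B fusion (C10–CH3 and C5–H on the same face; 4aR,8aS in the names below).
Remark: 2,3-bis(phenylsulfonyl)prop-1-ene (4) and 4-(bromomethyl)furan-2(5H)-one (13) are taken as purchasable reagents.

## Route

Step 1
Reactants: 1 (S)-(+)-carvone
Product: 2 (5S)-2,6-dimethyl-5-(prop-1-en-2-yl)cyclohex-2-en-1-one (C6 epimers)
Conditions: LiN(i-Pr)2, THF, −78 °C; MeI, −78 to 0 °C
Reagents that add atoms: iodomethane, CI
Why: Kinetic enolate alkylation: the amide base removes the α' proton (C10–H) to give the cross-conjugated dienolate, which is C-methylated regiospecifically; the new C10 centre is left as a mixture because it is re-set in step 3, and C5 is untouched.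

Step 2
Reactants: 2 (5S)-2,6-dimethyl-5-(prop-1-en-2-yl)cyclohex-2-en-1-one
Product: 3 (3S)-2,6-dimethyl-3-(prop-1-en-2-yl)cyclohexan-1-one (C2/C6 epimers)
Conditions: LiBH(s-Bu)3, THF, −78 °C; then H2O
Reagents that add atoms: none
Why: Conjugate (1,4) hydride reduction of the β-unsubstituted enone by the bulky borohydride, then protonation of the enolate, should give the saturated ketone without touching the isopropenyl group; the C8 centre formed is epimerisable and is erased in step 5.

Step 3
Reactants: 3 (3S)-2,6-dimethyl-3-(prop-1-en-2-yl)cyclohexan-1-one; 4 2,3-bis(phenylsulfonyl)prop-1-ene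
Product: 6 (4aR,8aS)-2,5,5,8a-tetramethyl-7-(phenylsulfonyl)octahydronaphthalen-1(2H)-one (cis-fused; C2/C7 epimers), via vinyl sulfone ketone 5 (not isolated)
Conditions: Fe(acac)3 (0.3 equiv), PhSiH3, EtOH/ethylene glycol, 60 °C; then NaOEt, EtOH, 0 °C to rt, same flask
Reagents that add atoms: none
Why: Proposed new method: an iron hydride formed from Fe(acac)3 and PhSiH3 transfers a hydrogen atom to the CH2 of the isopropenyl group of 3, and the tertiary C4 radical adds to the CH2 terminus of 4 and loses the allylic sulfonyl group (β-scission, or reduction to the α-sulfonyl anion and E1cB), which forms C3–C4 and leaves the 2-sulfonylallyl acceptor 5; ethoxide then enolises the ketone toward C10 and the enolate adds to C1 of the vinyl sulfone, which forms C1–C10. The closest known reaction types are the iron-hydride reductive coupling of 1,1-disubstituted alkenes with vinyl sulfones and acrylates, radical allylation by addition–fragmentation of 2-substituted allyl sulfones, and the α,α'-annulation of enamines with 2-(bromomethyl)acrylates, but their union in one flask on a ketone of this kind is untested. Ring A closes in the 6-endo-trig mode (both carbons of the acceptor alkene end in the ring), as in those α,α'-annulations. C4 is not stereogenic; C10 is controlled by the C5 stereocentre, because the four-atom tether can reach the enolate carbon along the near-perpendicular trajectory only on its own face, which puts C1 cis to C4 and gives the cis fusion (a trans fusion would need a boat-like ring B); the sulfone-bearing carbon and C8 are left as mixtures because both are erased later. The step needs hydrogen-atom transfer to one alkene only (the isopropenyl group is the sole electron-rich alkene; 4 and 5 are electron-poor), addition at C3 and not C2 of the acceptor (polarity and sterics of a 1,1-disubstituted vinyl sulfone), and closure from C10 and not C8 (the C8 enolate could only form an eight-membered ring and reverts).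

Step 4
Reactants: 6 (4aR,8aS)-2,5,5,8a-tetramethyl-7-(phenylsulfonyl)octahydronaphthalen-1(2H)-one
Product: 7 (4aR,8aS)-2,5,5,8a-tetramethyloctahydronaphthalen-1(2H)-one (cis-fused; C2 epimers)
Conditions: Na(Hg) (6% Na), Na2HPO4, MeOH/THF, −20 °C
Reagents that add atoms: none
Why: Reductive desulfonylation (electron transfer, C–S cleavage, protonation) should remove the activating group from C2 of ring A; the buffered, cold conditions should spare the hindered ketone, and no fusion stereocentre is touched.

Step 5
Reactants: 7 (4aR,8aS)-2,5,5,8a-tetramethyloctahydronaphthalen-1(2H)-one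
Product: 8 (4aR,8aS)-2,5,5,8a-tetramethyl-3,4,4a,5,6,7,8,8a-octahydronaphthalen-1-yl trifluoromethanesulfonate
Conditions: KN(SiMe3)2, THF, −78 to 0 °C; PhNTf2, −78 °C to rt
Reagents that add atoms: N-phenylbis(trifluoromethanesulfonimide), O=S(=O)(N(c1ccccc1)S(=O)(=O)C(F)(F)F)C(F)(F)F
Why: Enol triflate formation: only C8 carries an α-hydrogen (C10 is quaternary), so the potassium enolate and its O-triflate should form regiospecifically as the tetrasubstituted C8=C9 alkene, which also erases the C8 stereocentre.

Step 6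
Reactants: 8 (4aR,8aS)-2,5,5,8a-tetramethyl-3,4,4a,5,6,7,8,8a-octahydronaphthalen-1-yl trifluoromethanesulfonate
Product: 9 (4aR,8aS)-1-ethenyl-2,5,5,8a-tetramethyl-3,4,4a,5,6,7,8,8a-octahydronaphthalene
Conditions: CH2=CHSnBu3, Pd(PPh3)4 (cat.), LiCl, THF, reflux
Reagents that add atoms: tributyl(vinyl)stannane, C=C[Sn](CCCC)(CCCC)CCCC
Why: Stille coupling of the enol triflate with the vinylstannane (LiCl-assisted oxidative addition to zerovalent palladium, transmetalation, reductive elimination) should form C9–C11 and leave the C8=C9 alkene in place.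

Step 7
Reactants: 10 but-2-yne-1,4-diol
Product: 11 4-[(tert-butyldimethylsilyl)oxy]but-2-yn-1-ol
Conditions: NaH (1 equiv), THF, 0 °C; TBSCl, rt
Reagents that add atoms: tert-butyldimethylsilyl chloride, CC(C)(C)[Si](C)(C)Cl
Why: Monosilylation of a symmetrical diol through its poorly soluble monosodium alkoxide (O-silylation) should limit double protection.

Step 8
Reactants: 11 4-[(tert-butyldimethylsilyl)oxy]but-2-yn-1-ol
Product: 12 (2Z)-4-[(tert-butyldimethylsilyl)oxy]-3-iodobut-2-en-1-ol
Conditions: NaAlH2(OCH2CH2OMe)2, THF, 0 °C to rt; then I2, THF, −78 °C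
Reagents that add atoms: iodine, II
Why: Hydroxyl-directed trans-hydroalumination of the propargylic alcohol places aluminium on the alkyne carbon remote from the free OH, and iodinolysis with retention should give the (Z)-vinyl iodide, which fixes the later C13=C14 geometry.

Step 9
Reactants: 13 4-(bromomethyl)furan-2(5H)-one
Product: 14 diethyl [(5-oxo-2,5-dihydrofuran-3-yl)methyl]phosphonate
Conditions: P(OEt)3, toluene, 110 °C
Reagents that add atoms: triethyl phosphite, CCOP(OCC)OCC
Why: Michaelis–Arbuzov reaction of the allylic bromide with triethyl phosphite should give the allylic phosphonate.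

Step 10
Reactants: 9 (4aR,8aS)-1-ethenyl-2,5,5,8a-tetramethyl-3,4,4a,5,6,7,8,8a-octahydronaphthalene; 12 (2Z)-4-[(tert-butyldimethylsilyl)oxy]-3-iodobut-2-en-1-ol
Product: 16 (2E)-3-{[(tert-butyldimethylsilyl)oxy]methyl}-5-[(4aR,8aS)-2,5,5,8a-tetramethyl-3,4,4a,5,6,7,8,8a-octahydronaphthalen-1-yl]pent-2-en-1-ol, via B-alkyl-9-BBN borane 15 (not isolated)
Conditions: 9-BBN-H dimer, THF, 0 °C to rt; then 12, Pd(dppf)Cl2 (cat.), AsPh3, Cs2CO3, DMF/THF/H2O, rt
Reagents that add atoms: none
Why: Hydroboration of the unhindered vinyl group (the tetrasubstituted ring alkene is inert to 9-BBN) gives the primary borane, and B-alkyl Suzuki–Miyaura coupling with the vinyl iodide should form C12–C13 with retention, so the chain ends cis to C15 and the silyloxymethyl group trans.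

Step 11
Reactants: 16 (2E)-3-{[(tert-butyldimethylsilyl)oxy]methyl}-5-[(4aR,8aS)-2,5,5,8a-tetramethyl-3,4,4a,5,6,7,8,8a-octahydronaphthalen-1-yl]pent-2-en-1-ol
Product: 17 (2E)-3-{[(tert-butyldimethylsilyl)oxy]methyl}-5-[(4aR,8aS)-2,5,5,8a-tetramethyl-3,4,4a,5,6,7,8,8a-octahydronaphthalen-1-yl]pent-2-enal
Conditions: MnO2 (activated), CH2Cl2, rt
Reagents that add atoms: none
Why: Allylic oxidation of the primary allylic alcohol with activated MnO2 should give the enal without over-oxidation or loss of alkene geometry.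

Step 12
Reactants: 17 (2E)-3-{[(tert-butyldimethylsilyl)oxy]methyl}-5-[(4aR,8aS)-2,5,5,8a-tetramethyl-3,4,4a,5,6,7,8,8a-octahydronaphthalen-1-yl]pent-2-enal; 14 diethyl [(5-oxo-2,5-dihydrofuran-3-yl)methyl]phosphonate
Product: 18 4-[(1E,3E)-4-{[(tert-butyldimethylsilyl)oxy]methyl}-6-[(4aR,8aS)-2,5,5,8a-tetramethyl-3,4,4a,5,6,7,8,8a-octahydronaphthalen-1-yl]hexa-1,3-dien-1-yl]furan-2(5H)-one
Conditions: 14, LiN(SiMe3)2, THF, −78 °C; then 17, −78 to 0 °C
Reagents that add atoms: none
Why: Vinylogous Horner–Wadsworth–Emmons olefination: the phosphonate-stabilised anion reacts at its phosphorus-bearing carbon with the enal, and the stabilised reagent should give the (E)-C15=C16 alkene.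

Step 13
Reactants: 18 4-[(1E,3E)-4-{[(tert-butyldimethylsilyl)oxy]methyl}-6-[(4aR,8aS)-2,5,5,8a-tetramethyl-3,4,4a,5,6,7,8,8a-octahydronaphthalen-1-yl]hexa-1,3-dien-1-yl]furan-2(5H)-one
Product: 19 4-[(1E,3E)-4-(hydroxymethyl)-6-[(4aR,8aS)-2,5,5,8a-tetramethyl-3,4,4a,5,6,7,8,8a-octahydronaphthalen-1-yl]hexa-1,3-dien-1-yl]furan-2(5H)-one (CNP0232848.3)
Conditions: HF·pyridine, pyridine, THF, 0 °C to rt
Reagents that add atoms: none
Why: Fluoride-mediated cleavage of the primary silyl ether under buffered, non-basic conditions should release the allylic alcohol and spare the butenolide and the triene.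

## Compound list

1 | (S)-(+)-carvone, (5S)-2-methyl-5-(prop-1-en-2-yl)cyclohex-2-en-1-one | CC(=C)[C@H]1CC=C(C)C(=O)C1 | starting material
2 | (5S)-2,6-dimethyl-5-(prop-1-en-2-yl)cyclohex-2-en-1-one (C6 epimers) | CC(=C)[C@H]1CC=C(C)C(=O)C1C | intermediate
3 | (3S)-2,6-dimethyl-3-(prop-1-en-2-yl)cyclohexan-1-one (C2/C6 epimers) | CC(=C)[C@H]1CCC(C)C(=O)C1C | intermediate
4 | 2,3-bis(phenylsulfonyl)prop-1-ene | C=C(CS(=O)(=O)c1ccccc1)S(=O)(=O)c1ccccc1 | starting material
5 | (3S)-2,6-dimethyl-3-[2-methyl-4-(phenylsulfonyl)pent-4-en-2-yl]cyclohexan-1-one | C=C(CC(C)(C)[C@H]1CCC(C)C(=O)C1C)S(=O)(=O)c1ccccc1 | intermediate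
6 | (4aR,8aS)-2,5,5,8a-tetramethyl-7-(phenylsulfonyl)octahydronaphthalen-1(2H)-one (cis-fused; C2/C7 epimers) | CC1C(=O)[C@@]2(C)CC(S(=O)(=O)c3ccccc3)CC(C)(C)[C@H]2CC1 | intermediate
7 | (4aR,8aS)-2,5,5,8a-tetramethyloctahydronaphthalen-1(2H)-one (cis-fused; C2 epimers) | CC1C(=O)[C@@]2(C)CCCC(C)(C)[C@H]2CC1 | intermediate
8 | (4aR,8aS)-2,5,5,8a-tetramethyl-3,4,4a,5,6,7,8,8a-octahydronaphthalen-1-yl trifluoromethanesulfonate | CC1=C(OS(=O)(=O)C(F)(F)F)[C@@]2(C)CCCC(C)(C)[C@H]2CC1 | intermediate
9 | (4aR,8aS)-1-ethenyl-2,5,5,8a-tetramethyl-3,4,4a,5,6,7,8,8a-octahydronaphthalene | CC1=C(C=C)[C@@]2(C)CCCC(C)(C)[C@H]2CC1 | intermediate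
10 | but-2-yne-1,4-diol | OCC#CCO | starting material
11 | 4-[(tert-butyldimethylsilyl)oxy]but-2-yn-1-ol | OCC#CCO[Si](C)(C)C(C)(C)C | intermediate
12 | (2Z)-4-[(tert-butyldimethylsilyl)oxy]-3-iodobut-2-en-1-ol | OC/C=C(\I)CO[Si](C)(C)C(C)(C)C | intermediate
13 | 4-(bromomethyl)furan-2(5H)-one | BrCC1=CC(=O)OC1 | starting material
14 | diethyl [(5-oxo-2,5-dihydrofuran-3-yl)methyl]phosphonate | CCOP(=O)(OCC)CC1=CC(=O)OC1 | intermediate
15 | 9-{2-[(4aR,8aS)-2,5,5,8a-tetramethyl-3,4,4a,5,6,7,8,8a-octahydronaphthalen-1-yl]ethyl}-9-borabicyclo[3.3.1]nonane | CC1=C(CCB2C3CCCC2CCC3)[C@@]2(C)CCCC(C)(C)[C@H]2CC1 | intermediate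
16 | (2E)-3-{[(tert-butyldimethylsilyl)oxy]methyl}-5-[(4aR,8aS)-2,5,5,8a-tetramethyl-3,4,4a,5,6,7,8,8a-octahydronaphthalen-1-yl]pent-2-en-1-ol | CC1=C(CC/C(CO[Si](C)(C)C(C)(C)C)=C\CO)[C@@]2(C)CCCC(C)(C)[C@H]2CC1 | intermediate
17 | (2E)-3-{[(tert-butyldimethylsilyl)oxy]methyl}-5-[(4aR,8aS)-2,5,5,8a-tetramethyl-3,4,4a,5,6,7,8,8a-octahydronaphthalen-1-yl]pent-2-enal | CC1=C(CC/C(CO[Si](C)(C)C(C)(C)C)=C\C=O)[C@@]2(C)CCCC(C)(C)[C@H]2CC1 | intermediate
18 | 4-[(1E,3E)-4-{[(tert-butyldimethylsilyl)oxy]methyl}-6-[(4aR,8aS)-2,5,5,8a-tetramethyl-3,4,4a,5,6,7,8,8a-octahydronaphthalen-1-yl]hexa-1,3-dien-1-yl]furan-2(5H)-one | CC1=C(CC/C(=C\C=C\C2=CC(=O)OC2)CO[Si](C)(C)C(C)(C)C)[C@@]2(C)CCCC(C)(C)[C@H]2CC1 | intermediate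
19 | 4-[(1E,3E)-4-(hydroxymethyl)-6-[(4aR,8aS)-2,5,5,8a-tetramethyl-3,4,4a,5,6,7,8,8a-octahydronaphthalen-1-yl]hexa-1,3-dien-1-yl]furan-2(5H)-one | CC1=C(CC/C(=C\C=C\C2=CC(=O)OC2)CO)[C@@]2(C)CCCC(C)(C)[C@H]2CC1 | target

## Step count and risks

Total steps: 13. Longest linear sequence: 10 steps (steps 1–6 and 10–13).

Steps most likely to fail:

1. Step 3 (proposed new method). The C4 radical may be reduced to the isopropyl group before it adds, or may add to 5 in place of 4 and give oligomers. Ethoxide may isomerise the 2-sulfonylallyl unit to the internal vinyl sulfone before ring closure, and reversible Michael addition may erode the cis selectivity. Fallback with known chemistry, setting out from 3: iron-hydride reductive olefin coupling with acrolein (Fe(acac)3, PhSiH3, EtOH/ethylene glycol, 60 °C) should give the keto aldehyde F1. Intramolecular aldol addition of the C10 enolate to the aldehyde (KOH, MeOH, 0 °C) should close ring A under the same tether control and give the cis-fused β-hydroxy ketone F2. Thiocarbonyldiimidazole (DMAP, CH2Cl2) should give the imidazolyl thiocarbonate F3 without base-induced retro-aldol, and Barton–McCombie deoxygenation (Bu3SnH, AIBN, toluene, 80 °C) should give 7, where the route is rejoined; step 4 is then not needed.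

2. Step 6. Oxidative addition at the hindered, tetrasubstituted enol triflate may be slow, so that triflate hydrolysis, reduction or stannane homocoupling take over. Fallback setting out from 7: hydrazine hydrate and Et3N in refluxing EtOH should give the hydrazone F4. Iodine with tetramethylguanidine in Et2O (Barton vinyl iodide synthesis) should give the vinyl iodide F5, a more reactive electrophile. Stille coupling with tributyl(vinyl)stannane (Pd(PPh3)4, THF, 60 °C) should then give 9, where the route is rejoined; triflate 8 is bypassed.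

3. Step 12. The base may deprotonate the ring CH2 of the butenolide and cause self-condensation of 14, the anion may attack through its α-carbon, or the E selectivity may be poor on the β,β-disubstituted enal. Fallback setting out from 17: the boron variant of the Takai olefination (CrCl2, Cl2CHBpin, LiI, THF, rt) should give the (E,E)-dienyl pinacol boronate F6. Suzuki–Miyaura coupling with 4-bromofuran-2(5H)-one (Pd(dppf)Cl2, K3PO4, THF/H2O, rt) should then give 18, where the route is rejoined.

## Further compounds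

F1 | step 3 | 4-methyl-4-[(1S)-2,4-dimethyl-3-oxocyclohexyl]pentanal | O=CCCC(C)(C)[C@H]1CCC(C)C(=O)C1C
F2 | step 3 | (4aR,8aR)-8-hydroxy-2,5,5,8a-tetramethyloctahydronaphthalen-1(2H)-one (cis-fused; carbinol epimers) | CC1C(=O)[C@@]2(C)C(O)CCC(C)(C)[C@H]2CC1
F3 | step 3 | O-(imidazol-1-ylthiocarbonyl) derivative of F2 | CC1C(=O)[C@@]2(C)C(OC(=S)n3ccnc3)CCC(C)(C)[C@H]2CC1
F4 | step 6 | hydrazone of (4aR,8aS)-2,5,5,8a-tetramethyloctahydronaphthalen-1(2H)-one | CC1C(=NN)[C@@]2(C)CCCC(C)(C)[C@H]2CC1
F5 | step 6 | (4aR,8aS)-1-iodo-2,5,5,8a-tetramethyl-3,4,4a,5,6,7,8,8a-octahydronaphthalene | CC1=C(I)[C@@]2(C)CCCC(C)(C)[C@H]2CC1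
F6 | step 12 | tert-butyldimethylsilyl ether of (2E,4E)-2-{2-[(4aR,8aS)-2,5,5,8a-tetramethyl-3,4,4a,5,6,7,8,8a-octahydronaphthalen-1-yl]ethyl}-5-(4,4,5,5-tetramethyl-1,3,2-dioxaborolan-2-yl)penta-2,4-dien-1-ol | CC1=C(CC/C(CO[Si](C)(C)C(C)(C)C)=C\C=C\B2OC(C)(C)C(C)(C)O2)[C@@]2(C)CCCC(C)(C)[C@H]2CC1
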